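**Plan**

1. Retrosynthetic cuts: first the C11–O aryl ether, then both ring-B bonds C7–C8 and C9–C10 in one Diels–Alder event, then the ring A–vinyl bond C5–C6 (Stille), back to 2,2-dimethylcyclohexane-1,3-dione, but-2-yn-1-ol and umbelliferone.
2. Enabling feature: in ring B the methyl C12 (on C8) and the oxymethylene C11 (on C9) sit on neighbouring carbons beside quaternary C10, which is the footprint of MeC≡C–CHO added across the ring-A diene C10=C5–C6=C7.
3. Forward order: ring A is carried as an achiral monoketal diene; ring B closes by a catalytic asymmetric [4+2]; then C6 is oxygenated by hydroboration/oxidation, the enone is conjugated, the C3 ketone is reduced and the coumarin is attached last.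
4. Stereochemistry: C10 from the chiral oxazaborolidinium catalyst; C5 from syn hydroboration anti to the C10 methyl; C9 from dienolate protonation anti to the C10 methyl; C3 from axial hydride delivery giving the equatorial alcohol. The target is (3R,5S,9R,10S).
5. Numbering used for locants only (configuration is always given by CIP descriptors): ring A = C1–C5 and C10, ring B = C5–C10, C11 = CH2 on C9, C12 = CH3 on C8, C13/C14 = CH3 on C4, C15 = CH3 on C10.

Key step: step 6

Assumption: the sense of induction of the catalyst with this diene/ynal pair cannot be derived with certainty, because with an alkynyl dienophile the endo or exo placement of the diene decides which diene face reacts. The (S)-catalyst is written, and its (R)-antipode would replace it without other change if the first run delivers the (10S)-adduct.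

**Route**

Step 1
Reactants: 1 2,2-dimethylcyclohexane-1,3-dione
Product: 2 6,6-dimethyl-1,4-dioxaspiro[4.5]decan-7-one
Conditions: ethylene glycol (1.1 equiv), p-toluenesulfonic acid monohydrate (cat.), benzene, reflux, Dean–Stark
Reagents that add atoms: ethylene glycol, OCCO
Why: Acid-catalysed ketalization (dioxolane formation) with one equivalent of diol should stop at the monoketal, because the remaining carbonyl is then neopentyl-type and shielded by the neighbouring dioxolane-bearing quaternary unit.

Step 2
Reactants: 2 6,6-dimethyl-1,4-dioxaspiro[4.5]decan-7-one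
Product: 4 6,6,8-trimethyl-1,4-dioxaspiro[4.5]decan-7-one (racemic), via lithium enolate 3 (not isolated)
Conditions: LiN(i-Pr)2 (LDA, commercial solution), THF, −78 °C; MeI, −78 → 0 °C
Reagents that add atoms: iodomethane, CI
Why: Enolate alkylation: the ketone has only one enolisable α-carbon, so deprotonation and SN2 methylation are regiochemically unambiguous, and the stereocentre formed is erased in step 3.

Step 3
Reactants: 4 6,6,8-trimethyl-1,4-dioxaspiro[4.5]decan-7-one
Product: 6 6,6,8-trimethyl-1,4-dioxaspiro[4.5]dec-7-en-7-yl trifluoromethanesulfonate, via lithium enolate 5 (not isolated)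
Conditions: LiN(i-Pr)2 (commercial solution), THF, −78 → 0 °C; PhNTf2, 0 °C → rt
Reagents that add atoms: N-phenylbis(trifluoromethanesulfonimide), O=S(=O)(N(c1ccccc1)S(=O)(=O)C(F)(F)F)C(F)(F)F
Why: Enol triflate formation by O-sulfonylation of the only possible (tetrasubstituted) lithium enolate, as practised on 2,2,6-trimethylcyclohexanone.

Step 4
Reactants: 6 6,6,8-trimethyl-1,4-dioxaspiro[4.5]dec-7-en-7-yl trifluoromethanesulfonate
Product: 7 7-ethenyl-6,6,8-trimethyl-1,4-dioxaspiro[4.5]dec-7-ene
Conditions: tributyl(vinyl)stannane, Pd(PPh3)4 (5 mol%), LiCl (3 equiv), THF, reflux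
Reagents that add atoms: tributyl(vinyl)stannane, C=C[Sn](CCCC)(CCCC)CCCC
Why: Stille coupling of a cyclohexenyl triflate with a vinylstannane under zerovalent palladium catalysis, established for the equally hindered 2,6,6-trimethylcyclohexenyl triflate, should give the ring-A diene without touching the ketal.

Step 5
Reactants: 8 but-2-yn-1-ol
Product: 9 but-2-ynal
Conditions: activated MnO2 (10 equiv), CH2Cl2, rt; filtered and kept as a titrated CH2Cl2 solution
Reagents that add atoms: none
Why: MnO2 oxidation of a propargylic alcohol stops at the aldehyde, and the volatile ynal is kept in solution to avoid loss and polymerisation.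

Step 6
Reactants: 7 7-ethenyl-6,6,8-trimethyl-1,4-dioxaspiro[4.5]dec-7-ene; 9 but-2-ynal
Product: 10 (10R)-3,3-(ethylenedioxy)drima-5,8-dien-11-al (ring-B 1,4-diene with C5=C6 and C8=C9, CHO on C9, CH3 on C8, quaternary C10)
Conditions: 9 (1.5 equiv), (S)-tetrahydro-1-(2-methylphenyl)-3,3-diphenyl-1H,3H-pyrrolo[1,2-c][1,3,2]oxazaborole (24 mol%) + HN(SO2CF3)2 (20 mol%), CH2Cl2, −78 → −20 °C
Reagents that add atoms: none
Why: Proposed new method: the N-protonated oxazaborolidine binds the formyl oxygen of 9 at boron, lowers the LUMO of the conjugated alkyne π bond and lets the s-cis diene 7 add in a concerted but asynchronous [4+2] cycloaddition in which C7–C8 bonding runs ahead of C9–C10 bonding. The closest known reaction types are thermal Diels–Alder additions of 2,6,6-trimethyl-1-vinylcyclohexene to acetylenic dienophiles and oxazaborolidinium-catalysed Diels–Alder reactions of ynals and 2-substituted enals with unhindered dienes; new here is catalyst-controlled attack at a fully substituted diene terminus to form a quaternary carbon. Ring B closes as a six-membered carbocycle in a suprafacial [4πs+2πs] mode, both σ bonds being made in the same event. C10, the only new stereocentre, is set by the catalyst, whose aryl groups screen one face of the bound ynal so that only one enantiotopic face of the C10 terminus can reach C9, ring A being achiral with C3 masked as a ketal. The step needs regioselectivity (C7 to C8, C10 to C9), which the substrate secures because the unsubstituted, unhindered terminus C7 carries the largest HOMO coefficient and attacks the electrophilic β-carbon of the activated ynal while the developing positive charge is spread over the C6–C5–C10 allyl unit and ends on the dialkylated C10. It also needs chemoselectivity, secured because the tetrasubstituted enal of 10 is a far poorer dienophile than 9, the dioxolane beside the gem-dimethyl carbon is a poor ligand for boron, and the acid is kept substoichiometric to the oxazaborolidine so that no free HN(SO2CF3)2 meets diene or ketal.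

Step 7
Reactants: 10 (10R)-3,3-(ethylenedioxy)drima-5,8-dien-11-al
Product: 11 (10R)-3,3-(ethylenedioxy)drima-5,8-dien-11-ol
Conditions: NaBH4, MeOH, 0 °C
Reagents that add atoms: none
Why: Borohydride 1,2-reduction of the aldehyde, the fully substituted β-carbon of the enal ruling out conjugate reduction, should leave the ketal and both alkenes untouched and creates no stereocentre.

Step 8
Reactants: 11 (10R)-3,3-(ethylenedioxy)drima-5,8-dien-11-ol
Product: 12 (10R)-11-(tert-butyldimethylsilyloxy)-3,3-(ethylenedioxy)drima-5,8-diene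
Conditions: TBSCl, imidazole, DMF, rt
Reagents that add atoms: tert-butyldimethylsilyl chloride, CC(C)(C)[Si](C)(C)Cl
Why: Silyl ether formation masks the primary allylic alcohol so that only the C6 hydroxyl made in step 9 is oxidised in step 10.

Step 9
Reactants: 12 (10R)-11-(tert-butyldimethylsilyloxy)-3,3-(ethylenedioxy)drima-5,8-diene
Product: 14 (5S,6R,10R)-11-(tert-butyldimethylsilyloxy)-3,3-(ethylenedioxy)drim-8-en-6-ol (5-H and 6-OH both anti to the C10 methyl), via C6 alkylborane 13 (not isolated)
Conditions: BH3·THF (1.5 equiv), THF, 0 °C → rt; then 3 M NaOH, 30% H2O2, 0 °C → rt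
Reagents that add atoms: hydrogen peroxide, OO
Why: Brown hydroboration–oxidation: borane adds syn and anti-Markovnikov across the trisubstituted C5=C6 bond (B to C6, H to C5) from the face opposite the axial C10 methyl, which sets the trans ring fusion at C5 and, after oxidation with retention, the C6 carbinol, while the tetrasubstituted C8=C9 bond flanked by quaternary C10 should react more slowly, as with the inert nuclear tetrasubstituted alkene of lanosterol-type dienes.

Step 10
Reactants: 14 (5S,6R,10R)-11-(tert-butyldimethylsilyloxy)-3,3-(ethylenedioxy)drim-8-en-6-ol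
Product: 15 (5S,10R)-11-(tert-butyldimethylsilyloxy)-3,3-(ethylenedioxy)drim-8-en-6-one
Conditions: Dess–Martin periodinane, CH2Cl2, rt
Reagents that add atoms: none
Why: Dess–Martin oxidation should convert the hindered secondary C6 alcohol into the ketone under conditions that leave ketal, silyl ether and the β,γ-alkene in place.

Step 11
Reactants: 15 (5S,10R)-11-(tert-butyldimethylsilyloxy)-3,3-(ethylenedioxy)drim-8-en-6-one
Product: 16 (5S,9R,10S)-11-(tert-butyldimethylsilyloxy)-3,3-(ethylenedioxy)drim-7-en-6-one
Conditions: 1,8-diazabicyclo[5.4.0]undec-7-ene (DBU, 0.3 equiv), CH2Cl2, rt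
Reagents that add atoms: none
Why: Base-catalysed β,γ- to α,β-enone isomerisation through the C6 dienolate, which should take up the proton at C9 on the face opposite the axial C10 methyl so that C11 ends up cis to that methyl (9R), conjugation with the ketone making the shift downhill.

Step 12
Reactants: 16 (5S,9R,10S)-11-(tert-butyldimethylsilyloxy)-3,3-(ethylenedioxy)drim-7-en-6-one
Product: 17 (5S,9R,10S)-11-hydroxydrim-7-ene-3,6-dione
Conditions: 2 M HCl, THF, rt → 40 °C
Reagents that add atoms: water, O
Why: Aqueous acid hydrolysis cleaves the dioxolane (acetal hydrolysis) and the primary silyl ether in one operation, the enone and the C5, C9 and C10 centres being expected to withstand dilute acid.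

Step 13
Reactants: 17 (5S,9R,10S)-11-hydroxydrim-7-ene-3,6-dione
Product: 18 (3R,5S,9R,10S)-3,11-dihydroxydrim-7-en-6-one
Conditions: NaBH4 (1.0 equiv), MeOH–CH2Cl2, −20 °C
Reagents that add atoms: none
Why: Chemoselective borohydride reduction of the saturated C3 ketone in the presence of the conjugated and far more hindered C6 enone, with axial hydride attack from the face opposite the axial C4 and C10 methyl groups giving the equatorial (3R) alcohol, the usual outcome for 4,4-dimethyl-3-keto terpenoids.

Step 14
Reactants: 18 (3R,5S,9R,10S)-3,11-dihydroxydrim-7-en-6-one; 19 umbelliferone (7-hydroxy-2H-chromen-2-one)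
Product: 20 ligupersin A, (3R,5S,9R,10S)-3-hydroxy-11-[(2-oxo-2H-chromen-7-yl)oxy]drim-7-en-6-one
Conditions: PPh3, DIAD, THF, 0 °C → rt
Reagents that add atoms: none
Why: Mitsunobu etherification: the acidic phenol of umbelliferone (pKa about 8) displaces the oxyphosphonium of the primary C11 carbinol by SN2 at a CH2 group, whereas the secondary C3 hydroxyl beside the gem-dimethyl carbon cannot be substituted, so no protecting group is needed and no stereocentre is touched.

**Compound list**

1 | 2,2-dimethylcyclohexane-1,3-dione | CC1(C)C(=O)CCCC1=O | starting material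
2 | 6,6-dimethyl-1,4-dioxaspiro[4.5]decan-7-one | CC1(C)C(=O)CCCC12OCCO2 | intermediate
3 | lithium 6,6-dimethyl-1,4-dioxaspiro[4.5]dec-7-en-7-olate | [Li]OC1=CCCC2(OCCO2)C1(C)C | intermediate
4 | 6,6,8-trimethyl-1,4-dioxaspiro[4.5]decan-7-one (racemic) | CC1CCC2(OCCO2)C(C)(C)C1=O | intermediate
5 | lithium 6,6,8-trimethyl-1,4-dioxaspiro[4.5]dec-7-en-7-olate | [Li]OC1=C(C)CCC2(OCCO2)C1(C)C | intermediate
6 | 6,6,8-trimethyl-1,4-dioxaspiro[4.5]dec-7-en-7-yl trifluoromethanesulfonate | CC1=C(OS(=O)(=O)C(F)(F)F)C(C)(C)C2(OCCO2)CC1 | intermediate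
7 | 7-ethenyl-6,6,8-trimethyl-1,4-dioxaspiro[4.5]dec-7-ene | C=CC1=C(C)CCC2(OCCO2)C1(C)C | intermediate
8 | but-2-yn-1-ol | CC#CCO | starting material
9 | but-2-ynal | CC#CC=O | intermediate
10 | (10R)-3,3-(ethylenedioxy)drima-5,8-dien-11-al | O=CC1=C(C)CC=C2C(C)(C)C3(OCCO3)CC[C@@]12C | intermediate
11 | (10R)-3,3-(ethylenedioxy)drima-5,8-dien-11-ol | OCC1=C(C)CC=C2C(C)(C)C3(OCCO3)CC[C@@]12C | intermediate
12 | (10R)-11-(tert-butyldimethylsilyloxy)-3,3-(ethylenedioxy)drima-5,8-diene | CC(C)(C)[Si](C)(C)OCC1=C(C)CC=C2C(C)(C)C3(OCCO3)CC[C@@]12C | intermediate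
13 | (5S,6R,10R)-6-boranyl-11-(tert-butyldimethylsilyloxy)-3,3-(ethylenedioxy)drim-8-ene | CC1=C(CO[Si](C)(C)C(C)(C)C)[C@]2(C)CCC3(OCCO3)C(C)(C)[C@H]2[C@H](B)C1 | intermediate
14 | (5S,6R,10R)-11-(tert-butyldimethylsilyloxy)-3,3-(ethylenedioxy)drim-8-en-6-ol | CC1=C(CO[Si](C)(C)C(C)(C)C)[C@]2(C)CCC3(OCCO3)C(C)(C)[C@H]2[C@H](O)C1 | intermediate
15 | (5S,10R)-11-(tert-butyldimethylsilyloxy)-3,3-(ethylenedioxy)drim-8-en-6-one | CC1=C(CO[Si](C)(C)C(C)(C)C)[C@]2(C)CCC3(OCCO3)C(C)(C)[C@H]2C(=O)C1 | intermediate
16 | (5S,9R,10S)-11-(tert-butyldimethylsilyloxy)-3,3-(ethylenedioxy)drim-7-en-6-one | CC1=CC(=O)[C@@H]2C(C)(C)C3(OCCO3)CC[C@@]2(C)[C@@H]1CO[Si](C)(C)C(C)(C)C | intermediate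
17 | (5S,9R,10S)-11-hydroxydrim-7-ene-3,6-dione | CC1=CC(=O)[C@@H]2C(C)(C)C(=O)CC[C@@]2(C)[C@@H]1CO | intermediate
18 | (3R,5S,9R,10S)-3,11-dihydroxydrim-7-en-6-one | CC1=CC(=O)[C@@H]2C(C)(C)[C@H](O)CC[C@@]2(C)[C@@H]1CO | intermediate
19 | umbelliferone | O=c1ccc2ccc(O)cc2o1 | starting material
20 | ligupersin A | CC1=CC(=O)[C@@H]2C(C)(C)[C@H](O)CC[C@@]2(C)[C@@H]1COc1ccc2ccc(=O)oc2c1 | target

**Step count**

Total: 14 steps. Longest linear sequence: 13 steps (steps 1–4 and 6–14 from dione 1).

**Steps most likely to fail**

Step 6 (proposed new method). The diene may react too slowly at its tetrasubstituted terminus (the s-cis form is twisted by the gem-dimethyl group), the catalyst may discriminate the diene faces poorly, or acid may isomerise the diene or open the ketal. Fallback with known chemistry: from diene 7 and ynal 9 the cycloaddition is run thermally without catalyst (toluene, 110 °C, sealed tube, trace of BHT), the established mode for 2,6,6-trimethyl-1-vinylcyclohexenes and acetylenic dienophiles, to give the racemic 3,3-(ethylenedioxy)drima-5,8-dien-11-al F1. NaBH4 reduction as in step 7 gives the racemic 3,3-(ethylenedioxy)drima-5,8-dien-11-ol F2. This is esterified with (S)-2-methoxy-2-phenylacetic acid (DCC, DMAP, CH2Cl2), the two diastereomeric esters are separated by chromatography or crystallisation, and the (10R)-configured (S)-2-methoxy-2-phenylacetate F3 is saponified (LiOH, THF–H2O) to rejoin the route at alcohol 11.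

Step 9. Borane may also attack the tetrasubstituted C8=C9 bond, or add too slowly to the C5=C6 bond between two quaternary carbons. Fallback: it sets out from aldehyde 10, in which C8=C9 is deactivated by the formyl group. Buffered mCPBA (NaHCO3, CH2Cl2, 0 °C) should epoxidise only C5=C6, anti to the C10 methyl, to give the (10S)-5,6-epoxy-3,3-(ethylenedioxy)drim-8-en-11-al F4. NaBH4 gives the 5,6-epoxy-3,3-(ethylenedioxy)drim-8-en-11-ol F5, and TBSCl/imidazole its 11-(tert-butyldimethylsilyl) ether F6. Meinwald rearrangement (BF3·OEt2, CH2Cl2, −78 °C, hydride shift from C6 to C5 on the face of the C10 methyl) gives the cis-fused (5R,10R)-11-(tert-butyldimethylsilyloxy)-3,3-(ethylenedioxy)drim-8-en-6-one F7. K2CO3 in MeOH then moves the double bond into conjugation and equilibrates C5 to the trans ring fusion, rejoining the route at enone 16.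

Step 14. Substitution at the β-branched C11 next to quaternary C10 may be slow, and the activated carbinol may instead eliminate across C9–C11, since the C9 hydrogen is vinylogously acidic. Fallback: the ether is made earlier, setting out from alcohol 14, where C11 is still a primary allylic carbinol and C9 carries no hydrogen. Bu4NF (THF) gives the (5S,6R,10R)-3,3-(ethylenedioxy)drim-8-ene-6,11-diol F8. Mitsunobu reaction with 19 (PPh3, DIAD, THF) should etherify only the unhindered allylic C11 hydroxyl to give the (5S,6R,10R)-3,3-(ethylenedioxy)-11-[(2-oxo-2H-chromen-7-yl)oxy]drim-8-en-6-ol F9. Dess–Martin oxidation gives the (5S,10R)-3,3-(ethylenedioxy)-11-[(2-oxo-2H-chromen-7-yl)oxy]drim-8-en-6-one F10. Dilute HCl in THF removes the ketal and conjugates the enone through the dienol (protonation at C9 anti to the C10 methyl; acid is chosen because base would expel the aryloxide from the dienolate), giving the (5S,9R,10S)-11-[(2-oxo-2H-chromen-7-yl)oxy]drim-7-ene-3,6-dione F11. NaBH4 at −20 °C as in step 13 reduces the C3 ketone and rejoins the route at 20.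

Further compounds
F1 | step 6 | racemic 3,3-(ethylenedioxy)drima-5,8-dien-11-al | O=CC1=C(C)CC=C2C(C)(C)C3(OCCO3)CCC12C
F2 | step 6 | racemic 3,3-(ethylenedioxy)drima-5,8-dien-11-ol | OCC1=C(C)CC=C2C(C)(C)C3(OCCO3)CCC12C
F3 | step 6 | (10R)-3,3-(ethylenedioxy)drima-5,8-dien-11-yl (S)-2-methoxy-2-phenylacetate | CO[C@H](C(=O)OCC1=C(C)CC=C2C(C)(C)C3(OCCO3)CC[C@@]12C)c1ccccc1
F4 | step 9 | (10S)-5,6-epoxy-3,3-(ethylenedioxy)drim-8-en-11-al, epoxide anti to the C10 methyl | O=CC1=C(C)C[C@H]2O[C@]23C(C)(C)C4(OCCO4)CC[C@@]13C
F5 | step 9 | (10S)-5,6-epoxy-3,3-(ethylenedioxy)drim-8-en-11-ol, epoxide anti to the C10 methyl | OCC1=C(C)C[C@H]2O[C@]23C(C)(C)C4(OCCO4)CC[C@@]13C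
F6 | step 9 | (10S)-11-(tert-butyldimethylsilyloxy)-5,6-epoxy-3,3-(ethylenedioxy)drim-8-ene, epoxide anti to the C10 methyl | CC(C)(C)[Si](C)(C)OCC1=C(C)C[C@H]2O[C@]23C(C)(C)C4(OCCO4)CC[C@@]13C
F7 | step 9 | (5R,10R)-11-(tert-butyldimethylsilyloxy)-3,3-(ethylenedioxy)drim-8-en-6-one (cis-fused C5 epimer of 15) | CC1=C(CO[Si](C)(C)C(C)(C)C)[C@]2(C)CCC3(OCCO3)C(C)(C)[C@@H]2C(=O)C1
F8 | step 14 | (5S,6R,10R)-3,3-(ethylenedioxy)drim-8-ene-6,11-diol | CC1=C(CO)[C@]2(C)CCC3(OCCO3)C(C)(C)[C@H]2[C@H](O)C1
F9 | step 14 | (5S,6R,10R)-3,3-(ethylenedioxy)-11-[(2-oxo-2H-chromen-7-yl)oxy]drim-8-en-6-ol | CC1=C(COc2ccc3ccc(=O)oc3c2)[C@]4(C)CCC5(OCCO5)C(C)(C)[C@H]4[C@H](O)C1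
F10 | step 14 | (5S,10R)-3,3-(ethylenedioxy)-11-[(2-oxo-2H-chromen-7-yl)oxy]drim-8-en-6-one | CC1=C(COc2ccc3ccc(=O)oc3c2)[C@]4(C)CCC5(OCCO5)C(C)(C)[C@H]4C(=O)C1
F11 | step 14 | (5S,9R,10S)-11-[(2-oxo-2H-chromen-7-yl)oxy]drim-7-ene-3,6-dione | CC1=CC(=O)[C@@H]2C(C)(C)C(=O)CC[C@@]2(C)[C@@H]1COc1ccc2ccc(=O)oc2c1
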